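**Retrosynthetic overview**
1. The target is (2S)-7,4'-dihydroxyflavan-(4β→8)-epiafzelechin-(4β→8)-epiafzelechin. Both C4–C8 interflavan bonds are cut (capture of C4 cations by C8, built from the bottom up). This leaves flavan-4-ol 21 and two copies of one monomer, tri-O-benzyl-epiafzelechin 13.
2. Monomer 13 comes from racemic flavan-3-one 12 by transfer hydrogenation under dynamic kinetic resolution, which sets C2 and C3 (2,3-cis) together.
3. Ketone 12 comes from the flat, achiral 2-benzylbenzofuran 7 by an oxidative, dearomatising ring expansion. The furan ring (O1, C2, C3, C3a, C7a) takes up its exocyclic benzylic carbon and becomes the pyran ring (O1, C2, C3, C4, C4a, C8a).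
4. Enabling feature: in the epiafzelechin C ring, O1 sits on C2, which also bears the 4-hydroxyphenyl B ring; C3 is oxygenated; C4 is benzylic to the phloroglucinol A ring (O at C5, C7, C8a). Moving O1 from C2 to C3 gives a benzofuran. The A-ring oxygens carry an o-quinone methide at C4, and the B ring activates C2.
5. Ring order: furan (step 2); pyran C rings of the lower and middle units (step 4, one batch); C ring of the top unit by oxa-Michael closure (step 10); then C4–C8 middle→lower (step 8) and C4–C8 top→middle (step 12).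

Key step: step 4

Assumption: in step 5 the (R,R)-Ru–TsDPEN catalyst is taken to give the (3R)-alcohol, treating the C2 side of the ketone as the aryl-bearing side of the usual model. If the sense is opposite, the equally available (S,S)-catalyst is used and nothing else changes. Compounds 1, 3, 17 and 18 are taken as commercial.

Step 1
Reactants: 1 2,4,6-trihydroxybenzaldehyde
Product: 2 2,4-bis(benzyloxy)-6-hydroxybenzaldehyde
Conditions: BnBr (2.05 equiv), K2CO3 (2.1 equiv), DMF, rt
Reagents that add atoms: benzyl bromide, BrCc1ccccc1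
Why: Williamson etherification, in which the 4-OH and one ortho-OH are alkylated while the last ortho-OH is held back by its hydrogen bond to the aldehyde, so two equivalents of halide should stop at the dibenzyl ether.

Step 2
Reactants: 2 2,4-bis(benzyloxy)-6-hydroxybenzaldehyde; 3 1-[4-(benzyloxy)phenyl]-2-bromoethan-1-one
Product: 5 [4,6-bis(benzyloxy)-1-benzofuran-2-yl][4-(benzyloxy)phenyl]methanone, via phenacyl aryl ether 4 (not isolated)
Conditions: K2CO3, MeCN, 80 °C
Reagents that add atoms: none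
Why: Rap–Stoermer benzofuran synthesis, in which O-alkylation of the phenoxide is followed by intramolecular aldol condensation of the activated OCH2 onto the neighbouring aldehyde, with aromatisation driving the loss of water.

Step 3
Reactants: 5 [4,6-bis(benzyloxy)-1-benzofuran-2-yl][4-(benzyloxy)phenyl]methanone
Product: 7 4,6-bis(benzyloxy)-2-[4-(benzyloxy)benzyl]-1-benzofuran, via benzofuranyl carbinol 6 (not isolated)
Conditions: NaBH4, THF/MeOH, 0 °C; work-up, crude; then Et3SiH (5 equiv), TFA (2 equiv), CH2Cl2, −40 to 0 °C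
Reagents that add atoms: none
Why: Carbonyl reduction followed by ionic hydrogenation, in which the doubly stabilised (2-benzofuryl)(4-alkoxyphenyl)methyl cation forms with little acid at low temperature and is trapped by excess silane before it can alkylate another A ring, while aryl benzyl ethers and the furan double bond survive.

Step 4
Reactants: 7 4,6-bis(benzyloxy)-2-[4-(benzyloxy)benzyl]-1-benzofuran
Product: 12 rac-5,7-bis(benzyloxy)-2-[4-(benzyloxy)phenyl]chroman-3-one, via benzofuran 2,3-epoxide 8 (not isolated), via (Z)-acyl o-quinone methide 9 (not isolated), via hydroxyvinyl o-quinone methide 10 (not isolated), via 2H-chromen-3-ol 11 (not isolated)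
Conditions: DMDO (1.0 equiv, acetone), CH2Cl2 (0.01 M), 4 Å MS, −78 to −40 °C; then (PhO)2P(O)OH (10 mol %), −40 °C to rt, Ar
Reagents that add atoms: dimethyldioxirane (DMDO), CC1(C)OO1
Why: Proposed new method: DMDO epoxidises the enol-ether bond C2=C3 of the furan ring, and epoxide 8 ionises at C3–O because that cation is carried by the oxygens at C4, C6 and C7a of the benzo ring, so the furan C2–O1 bond breaks and the (Z)-acyl o-quinone methide 9 results, which is the known valence isomerisation of benzofuran epoxides. The CH2 group of 9 lies between the new ketone and the 4-benzyloxyphenyl ring, so the phosphoric acid shuttles its proton to give the 1-oxatriene 10. The only ring closed is the pyran, by oxa-6π electrocyclisation of 10 (in polar terms a 6-endo attack of O1 on the aryl-stabilised terminus of the protonated 2-hydroxyallyl cation, attack at the other terminus being a four-membered closure), so that O1 ends on the former exocyclic carbon, the five-membered ring has become six-membered in 11, and ketonisation gives 12. The closest known reaction types are the Achmatowicz ring expansion of furfuryl systems, the closure of vinyl o-quinone methides to 2H-chromenes and the Auwers coumaranone-to-flavonol expansion, none of which has been run on a 2-benzylbenzofuran. The one new stereocentre, C2, is formed without control and on purpose as a racemate, because it is α to the C3 ketone and is set in step 5 under epimerising conditions. The step needs epoxidation of C2=C3 before any arene or benzyl ether oxidation (secured by the enol-ether character of that bond and by one equivalent of oxidant consumed cold before enol 11 exists) and ring expansion ahead of 1,2-shifts, dimerisation or intermolecular C4 arylation (secured by the Z geometry inherited from the furan, the doubly activated CH2, high dilution and the absence of external nucleophiles).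

Step 5
Reactants: 12 rac-5,7-bis(benzyloxy)-2-[4-(benzyloxy)phenyl]chroman-3-one
Product: 13 (2R,3R)-5,7-bis(benzyloxy)-2-[4-(benzyloxy)phenyl]chroman-3-ol (5,7,4'-tri-O-benzyl-epiafzelechin)
Conditions: RuCl(p-cymene)[(R,R)-TsDPEN] (2 mol %), HCO2H/Et3N (5:2), CH2Cl2, 30 °C, Ar
Reagents that add atoms: none
Why: Noyori–Ikariya asymmetric transfer hydrogenation under dynamic kinetic resolution, as known for 1-aryl-2-tetralones and other α-aryl cyclic ketones, in which C2 (α to the ketone, benzylic, O-substituted) epimerises through enol 11, the catalyst fixes the face of hydride delivery at C3 (3R), and only the enantiomer with its 2-aryl group anti to the incoming hydride is reduced, which should give the 2,3-cis (2R,3R) alcohol.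

Step 6
Reactants: 13 5,7,4'-tri-O-benzyl-epiafzelechin
Product: 14 5,7,4'-tri-O-benzyl-4β-(2-ethoxyethoxy)-epiafzelechin (2α-aryl, 3α-OH, 4β-OR)
Conditions: DDQ (2 equiv), 2-ethoxyethanol (5 equiv), CH2Cl2, rt
Reagents that add atoms: 2-ethoxyethanol, CCOCCO
Why: DDQ benzylic C–H oxidation, in which hydride abstraction at C4 gives the cation stabilised by the phloroglucinol ring (easier than at C2) and the alcohol adds anti to the 3-OH, the C4 configuration being of no consequence since it is ionised again in step 8.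

Step 7
Reactants: 14 5,7,4'-tri-O-benzyl-4β-(2-ethoxyethoxy)-epiafzelechin
Product: 15 3-O-acetyl-5,7,4'-tri-O-benzyl-4β-(2-ethoxyethoxy)-epiafzelechin
Conditions: Ac2O, DMAP (cat.), pyridine, rt
Reagents that add atoms: acetic anhydride, CC(=O)OC(C)=O
Why: DMAP-catalysed acylation of the secondary 3-OH, which removes this hydroxyl as a competing nucleophile and tags the future middle unit.

Step 8
Reactants: 15 3-O-acetyl-5,7,4'-tri-O-benzyl-4β-(2-ethoxyethoxy)-epiafzelechin; 13 5,7,4'-tri-O-benzyl-epiafzelechin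
Product: 16 3-O-acetyl-5,7,4'-tri-O-benzyl-epiafzelechin-(4β→8)-5,7,4'-tri-O-benzyl-epiafzelechin
Conditions: Yb(OTf)3 (cat.), CH2Cl2, 0 °C to rt; 13 in slight excess
Reagents that add atoms: none
Why: Lewis acid-promoted Friedel–Crafts condensation of a flavan-4-yl cation with a flavan-3-ol, as used for 4β→8 proanthocyanidins, in which the cation of the 2,3-cis unit is attacked on its β face, anti to the 3-OAc, and C8 is the most nucleophilic free position of benzylated 13.

Step 9
Reactants: 17 1-[4-(benzyloxy)-2-hydroxyphenyl]ethan-1-one; 18 4-(benzyloxy)benzaldehyde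
Product: 19 (E)-1-[4-(benzyloxy)-2-hydroxyphenyl]-3-[4-(benzyloxy)phenyl]prop-2-en-1-one
Conditions: KOH, EtOH/H2O, rt
Reagents that add atoms: none
Why: Claisen–Schmidt condensation with a non-enolisable aldehyde, in which conjugation secures the E-chalcone.

Step 10
Reactants: 19 (E)-chalcone
Product: 20 rac-7-(benzyloxy)-2-[4-(benzyloxy)phenyl]chroman-4-one
Conditions: NaOAc, EtOH, reflux
Reagents that add atoms: none
Why: Chalcone–flavanone isomerisation by intramolecular oxa-Michael addition (6-endo-trig) of the 2'-phenoxide, which gives C2 as a racemate, with unchanged chalcone being recycled.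

Step 11
Reactants: 20 rac-7-(benzyloxy)-2-[4-(benzyloxy)phenyl]chroman-4-one
Product: 21 (2S,4S)-7-(benzyloxy)-2-[4-(benzyloxy)phenyl]chroman-4-ol (2,4-cis)
Conditions: RuCl(p-cymene)[(S,S)-TsDPEN] (1 mol %), HCO2H/Et3N (5:2), EtOAc, rt, stopped near half conversion
Reagents that add atoms: none
Why: Kinetic resolution of a flavanone by asymmetric transfer hydrogenation, in which the (S,S)-catalyst makes the (4S)-benzylic alcohol as with aryl alkyl ketones and hydride delivery anti to the 2-aryl group is matched only for the (2S)-ketone, so the (2R)-enantiomer of 20 stays unreduced and is removed by chromatography.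

Step 12
Reactants: 21 (2S,4S)-7-(benzyloxy)-2-[4-(benzyloxy)phenyl]chroman-4-ol; 16 acetylated hexa-O-benzyl dimer
Product: 22 (2S)-7,4'-di-O-benzylflavan-(4β→8)-[3-O-acetyl-5,7,4'-tri-O-benzyl-epiafzelechin]-(4β→8)-5,7,4'-tri-O-benzyl-epiafzelechin
Conditions: BF3·OEt2 (0.3 equiv), 4 Å MS, CH2Cl2, −40 to −10 °C; 16 in slight excess
Reagents that add atoms: none
Why: Lewis acid-catalysed Friedel–Crafts alkylation by a flavan-4-yl cation (4-arylflavan formation), in which the O1/7-O-stabilised cation is captured by the phloroglucinol-type rings of 16 rather than by its own resorcinol ring, C8 of the upper unit is the only free C8 and the site at which such dimers are known to be extended, and pseudo-axial attack on the half-chair cation with the 2-aryl group equatorial should set the new centre 2,4-trans (4β).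

Step 13
Reactants: 22 acetylated octa-O-benzyl trimer
Product: 23 (2S)-7,4'-di-O-benzylflavan-(4β→8)-5,7,4'-tri-O-benzyl-epiafzelechin-(4β→8)-5,7,4'-tri-O-benzyl-epiafzelechin
Conditions: NaOMe, MeOH/THF, 40 °C
Reagents that add atoms: none
Why: Zemplén-type transesterification of the single acetate, carried out while all phenols are still benzylated so that no base-sensitive free polyphenol is exposed and no stereocentre is touched.

Step 14
Reactants: 23 octa-O-benzyl trimer
Product: 24 (2S)-7,4'-dihydroxyflavan-(4β→8)-epiafzelechin-(4β→8)-epiafzelechin (CNP0257624.1)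
Conditions: H2 (1 atm), Pd(OH)2/C, THF/MeOH/H2O, rt; filtration, lyophilisation
Reagents that add atoms: none
Why: Global hydrogenolysis of eight aryl benzyl ethers under neutral conditions, as is standard for benzylated proanthocyanidins, in which the ring C2–O1 bonds and the interflavan C–C bonds should remain intact.

**Compound list**
1 | 2,4,6-trihydroxybenzaldehyde | O=Cc1c(O)cc(O)cc1O | starting material
2 | 2,4-bis(benzyloxy)-6-hydroxybenzaldehyde | O=Cc1c(O)cc(OCc2ccccc2)cc1OCc1ccccc1 | intermediate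
3 | 1-[4-(benzyloxy)phenyl]-2-bromoethan-1-one | O=C(CBr)c1ccc(OCc2ccccc2)cc1 | starting material
4 | 2,4-bis(benzyloxy)-6-{2-[4-(benzyloxy)phenyl]-2-oxoethoxy}benzaldehyde | O=Cc1c(OCC(=O)c2ccc(OCc3ccccc3)cc2)cc(OCc2ccccc2)cc1OCc1ccccc1 | intermediate
5 | [4,6-bis(benzyloxy)-1-benzofuran-2-yl][4-(benzyloxy)phenyl]methanone | O=C(c1ccc(OCc2ccccc2)cc1)c1cc2c(OCc3ccccc3)cc(OCc3ccccc3)cc2o1 | intermediate
6 | rac-[4,6-bis(benzyloxy)-1-benzofuran-2-yl][4-(benzyloxy)phenyl]methanol | OC(c1ccc(OCc2ccccc2)cc1)c1cc2c(OCc3ccccc3)cc(OCc3ccccc3)cc2o1 | intermediate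
7 | 4,6-bis(benzyloxy)-2-[4-(benzyloxy)benzyl]-1-benzofuran | c1ccccc1COc1ccc(Cc2cc3c(OCc4ccccc4)cc(OCc4ccccc4)cc3o2)cc1 | intermediate
8 | rac-2,3-epoxide of 7 (cis-fused oxireno[2,3-b]benzofuran) | c1ccccc1COc1ccc(CC23OC2c2c(OCc4ccccc4)cc(OCc4ccccc4)cc2O3)cc1 | intermediate
9 | (6Z)-3,5-bis(benzyloxy)-6-{3-[4-(benzyloxy)phenyl]-2-oxopropylidene}cyclohexa-2,4-dien-1-one | O=C(Cc1ccc(OCc2ccccc2)cc1)/C=C1\C(=O)C=C(OCc2ccccc2)C=C1OCc1ccccc1 | intermediate
10 | enol of 9 (6Z; 2-hydroxy-3-arylallylidene o-quinone methide, enol geometry open) | OC(=Cc1ccc(OCc2ccccc2)cc1)/C=C1\C(=O)C=C(OCc2ccccc2)C=C1OCc1ccccc1 | intermediate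
11 | rac-5,7-bis(benzyloxy)-2-[4-(benzyloxy)phenyl]-2H-chromen-3-ol | OC1=Cc2c(OCc3ccccc3)cc(OCc3ccccc3)cc2OC1c1ccc(OCc2ccccc2)cc1 | intermediate
12 | rac-5,7-bis(benzyloxy)-2-[4-(benzyloxy)phenyl]chroman-3-one | O=C1Cc2c(OCc3ccccc3)cc(OCc3ccccc3)cc2OC1c1ccc(OCc2ccccc2)cc1 | intermediate
13 | (2R,3R)-5,7-bis(benzyloxy)-2-[4-(benzyloxy)phenyl]chroman-3-ol | c1ccccc1COc1cc(OCc2ccccc2)c2c(c1)O[C@H](c1ccc(OCc3ccccc3)cc1)[C@H](O)C2 | intermediate
14 | 5,7,4'-tri-O-benzyl-4β-(2-ethoxyethoxy)-epiafzelechin | c1ccccc1COc1cc(OCc2ccccc2)c2c(c1)O[C@H](c1ccc(OCc3ccccc3)cc1)[C@H](O)[C@H]2OCCOCC | intermediate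
15 | 3-O-acetyl-5,7,4'-tri-O-benzyl-4β-(2-ethoxyethoxy)-epiafzelechin | c1ccccc1COc1cc(OCc2ccccc2)c2c(c1)O[C@H](c1ccc(OCc3ccccc3)cc1)[C@H](OC(C)=O)[C@H]2OCCOCC | intermediate
16 | 3-O-acetyl-5,7,4'-tri-O-benzyl-epiafzelechin-(4β→8)-5,7,4'-tri-O-benzyl-epiafzelechin | c1ccccc1COc1cc(OCc2ccccc2)c2c(c1)O[C@H](c1ccc(OCc3ccccc3)cc1)[C@H](OC(C)=O)[C@H]2c1c(OCc2ccccc2)cc(OCc2ccccc2)c2c1O[C@H](c1ccc(OCc3ccccc3)cc1)[C@H](O)C2 | intermediate
17 | 1-[4-(benzyloxy)-2-hydroxyphenyl]ethan-1-one | CC(=O)c1ccc(OCc2ccccc2)cc1O | starting material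
18 | 4-(benzyloxy)benzaldehyde | O=Cc1ccc(OCc2ccccc2)cc1 | starting material
19 | (E)-1-[4-(benzyloxy)-2-hydroxyphenyl]-3-[4-(benzyloxy)phenyl]prop-2-en-1-one | O=C(/C=C/c1ccc(OCc2ccccc2)cc1)c1ccc(OCc2ccccc2)cc1O | intermediate
20 | rac-7-(benzyloxy)-2-[4-(benzyloxy)phenyl]chroman-4-one | O=C1CC(c2ccc(OCc3ccccc3)cc2)Oc2cc(OCc3ccccc3)ccc12 | intermediate
21 | (2S,4S)-7-(benzyloxy)-2-[4-(benzyloxy)phenyl]chroman-4-ol | c1ccccc1COc1ccc([C@@H]2C[C@H](O)c3ccc(OCc4ccccc4)cc3O2)cc1 | intermediate
22 | acetylated octa-O-benzyl trimer (top 2,4-trans, 4β→8; middle 3-OAc, 4β→8) | c1ccccc1COc1ccc([C@@H]2C[C@@H](c3c(OCc4ccccc4)cc(OCc4ccccc4)c4c3O[C@H](c3ccc(OCc5ccccc5)cc3)[C@H](OC(C)=O)[C@H]4c3c(OCc4ccccc4)cc(OCc4ccccc4)c4c3O[C@H](c3ccc(OCc5ccccc5)cc3)[C@H](O)C4)c3ccc(OCc4ccccc4)cc3O2)cc1 | intermediate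
23 | octa-O-benzyl trimer, both 3-OH free | c1ccccc1COc1ccc([C@@H]2C[C@@H](c3c(OCc4ccccc4)cc(OCc4ccccc4)c4c3O[C@H](c3ccc(OCc5ccccc5)cc3)[C@H](O)[C@H]4c3c(OCc4ccccc4)cc(OCc4ccccc4)c4c3O[C@H](c3ccc(OCc5ccccc5)cc3)[C@H](O)C4)c3ccc(OCc4ccccc4)cc3O2)cc1 | intermediate
24 | (2S)-7,4'-dihydroxyflavan-(4β→8)-epiafzelechin-(4β→8)-epiafzelechin | Oc1ccc([C@@H]2C[C@@H](c3c(O)cc(O)c4c3O[C@H](c3ccc(O)cc3)[C@H](O)[C@H]4c3c(O)cc(O)c4c3O[C@H](c3ccc(O)cc3)[C@H](O)C4)c3ccc(O)cc3O2)cc1 | target

**Totals**
Total step count: 14.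
Longest linear sequence: 11 (steps 1–8, 12, 13, 14).

**Steps most likely to fail**

1. Step 4.
- Risk: the o-quinone methide may be diverted before it enolises. Possible diversions are a 1,2-shift of hydrogen or benzyl at the epoxide stage, dimerisation, and arylation at C4 by a second electron-rich A ring. The nascent enol may also be over-oxidised.
- Fallback: it sets out from 18, returns at 12, and keeps a five-to-six ring expansion using classical chemistry.
  - Commercial 4,6-dihydroxybenzofuran-3(2H)-one F1 is benzylated (BnBr, K2CO3, DMF) to 4,6-bis(benzyloxy)benzofuran-3(2H)-one F2.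
  - F2 is condensed with 18 (KOH, MeOH) to the (Z)-aurone F3.
  - F3 is brominated (pyridinium tribromide, CH2Cl2, 0 °C) to the aurone dibromide F4.
  - Treatment of F4 with KOH in EtOH (Auwers synthesis, coumaranone-to-flavonol ring expansion) gives 5,7,4'-tri-O-benzylkaempferol F5.
  - O-Benzylation gives 3,5,7,4'-tetra-O-benzylkaempferol F6.
  - LiAlH4 reduction gives the 3-benzyloxyflav-3-ene F7.
  - Mild aqueous acid hydrolysis of this enol ether gives 12.

2. Step 12.
- Risk: site selectivity may be poor (C8 of the upper unit against the two free C6 positions). Facial selectivity may be poor for a C4 cation without a 3-substituent. Elimination to a flavene and acid-induced scission of the existing interflavan bond are also possible.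
- Fallback: it sets out from 15 and 21, returns at 22, and reverses the order of assembly by orthogonal activation.
  - Thiolysis of 15 (2,6-dimethylbenzenethiol, BF3·OEt2, −78 °C) gives the 4β-(2,6-dimethylphenylthio) monomer F8. Its C4–S bond is inert to hard Lewis acids and it offers only two nucleophilic sites.
  - F8 is alkylated with 21 (BF3·OEt2, −78 to −40 °C) to the top–middle thioether dimer F9, which is purified at the dimer stage.
  - Soft activation of F9 (I2, Ag2O, CH2Cl2) in the presence of 13 forms the well-behaved epi-type 4β→8 bond last and gives 22.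

3. Step 5.
- Risk: epimerisation at C2 may be slower than reduction, so that the dynamic resolution collapses to a simple resolution. Facial discrimination may be low for a ketone flanked by two sp3 carbons, or the sense of induction may be opposite.
- Fallback: it sets out from 12, returns at 13, and replaces catalysis by substrate-controlled reduction plus classical resolution.
  - L-Selectride (THF, −78 °C) attacks anti to the 2-aryl group and gives the racemic 2,3-cis alcohol F10.
  - Esterification with (S)-2-methoxy-2-phenylacetic acid (DCC, DMAP) gives the (2R,3R)-ester F11 and the (2S,3S)-ester F12.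
  - The two esters are separated by chromatography or crystallisation.
  - Methanolysis of F11 (K2CO3, MeOH/THF) gives 13.

**Further compounds**
F1 | step 4 | 4,6-dihydroxybenzofuran-3(2H)-one | O=C1COc2cc(O)cc(O)c12
F2 | step 4 | 4,6-bis(benzyloxy)benzofuran-3(2H)-one | O=C1COc2cc(OCc3ccccc3)cc(OCc3ccccc3)c12
F3 | step 4 | (Z)-4,6-bis(benzyloxy)-2-[4-(benzyloxy)benzylidene]benzofuran-3(2H)-one | O=C1/C(=C/c2ccc(OCc3ccccc3)cc2)Oc2cc(OCc3ccccc3)cc(OCc3ccccc3)c12
F4 | step 4 | rac-4,6-bis(benzyloxy)-2-bromo-2-{bromo[4-(benzyloxy)phenyl]methyl}benzofuran-3(2H)-one | O=C1C(Br)(C(Br)c2ccc(OCc3ccccc3)cc2)Oc2cc(OCc3ccccc3)cc(OCc3ccccc3)c12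
F5 | step 4 | 5,7,4'-tri-O-benzylkaempferol | O=c1c(O)c(-c2ccc(OCc3ccccc3)cc2)oc2cc(OCc3ccccc3)cc(OCc3ccccc3)c12
F6 | step 4 | 3,5,7,4'-tetra-O-benzylkaempferol | O=c1c(OCc2ccccc2)c(-c2ccc(OCc3ccccc3)cc2)oc2cc(OCc3ccccc3)cc(OCc3ccccc3)c12
F7 | step 4 | rac-3,5,7-tris(benzyloxy)-2-[4-(benzyloxy)phenyl]-2H-chromene | C(c1ccccc1)OC1=Cc2c(OCc3ccccc3)cc(OCc3ccccc3)cc2OC1c1ccc(OCc2ccccc2)cc1
F8 | step 12 | 3-O-acetyl-5,7,4'-tri-O-benzyl-4β-(2,6-dimethylphenylthio)-epiafzelechin | c1ccccc1COc1cc(OCc2ccccc2)c2c(c1)O[C@H](c1ccc(OCc3ccccc3)cc1)[C@H](OC(C)=O)[C@H]2Sc1c(C)cccc1C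
F9 | step 12 | (2S)-7,4'-di-O-benzylflavan-(4β→8)-[3-O-acetyl-5,7,4'-tri-O-benzyl-4β-(2,6-dimethylphenylthio)-epiafzelechin] | c1ccccc1COc1ccc([C@@H]2C[C@@H](c3c(OCc4ccccc4)cc(OCc4ccccc4)c4c3O[C@H](c3ccc(OCc5ccccc5)cc3)[C@H](OC(C)=O)[C@H]4Sc3c(C)cccc3C)c3ccc(OCc4ccccc4)cc3O2)cc1
F10 | step 5 | rac-2,3-cis-5,7-bis(benzyloxy)-2-[4-(benzyloxy)phenyl]chroman-3-ol (both enantiomers) | c1ccccc1COc1cc(OCc2ccccc2)c2c(c1)O[C@H](c1ccc(OCc3ccccc3)cc1)[C@H](O)C2.c1ccccc1COc1cc(OCc2ccccc2)c2c(c1)O[C@@H](c1ccc(OCc3ccccc3)cc1)[C@@H](O)C2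
F11 | step 5 | (2R,3R)-5,7-bis(benzyloxy)-2-[4-(benzyloxy)phenyl]chroman-3-yl (S)-2-methoxy-2-phenylacetate | c1ccccc1COc1cc(OCc2ccccc2)c2c(c1)O[C@H](c1ccc(OCc3ccccc3)cc1)[C@H](OC(=O)[C@@H](OC)c1ccccc1)C2
F12 | step 5 | (2S,3S)-5,7-bis(benzyloxy)-2-[4-(benzyloxy)phenyl]chroman-3-yl (S)-2-methoxy-2-phenylacetate | c1ccccc1COc1cc(OCc2ccccc2)c2c(c1)O[C@@H](c1ccc(OCc3ccccc3)cc1)[C@@H](OC(=O)[C@@H](OC)c1ccccc1)C2
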